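**Strategy.** Atoms are numbered as in the daucanes (C1 angular carbon, C4 carbinol, C5 ring-fusion CH, C6 ester carbon, C8/C9 epoxide carbons). In the seven-membered ring (C1, C5–C10) the ester oxygen on C6 and the epoxide oxygen on C9 are separated only by C7 and C8, so a 6,9-dione has both of these carbons as enolisable α-positions. The ring is therefore closed by oxidising the bis-enolate of a monocyclic 1,5-diketone: a trans-1,2-disubstituted cyclopentane with acetyl on C5, 2-oxobutyl on quaternary C1 and a silylated isopropyl carbinol at C4. That single operation forms C7–C8, the seven-membered ring and the C8 methyl stereocentre, with both oxygens in place.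

Key step: step 7

**Remarks on the chemistry (made before the steps)**
- β is the face of the C1 methyl group and α the face of H5.
- The carbinol centre C6 (in 7–10) and the centres C9 and C10 (in 9–11) are expected as epimer mixtures that converge in step 5, so they are left open in names and SMILES. The enol ether/enolate geometry at C8=C9 in 14 and 15 is also left open.
- C8 in 16 is epimerisable and is drawn as the 8β-methyl epimer; either epimer serves, because C8 becomes trigonal in step 8.
- Assumption: the ligand enantiomer in step 1 is the one that gives the C1 configuration drawn.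
- Two points in the design are deliberate. The C10 arm is introduced with a trimethylsilyl group on C10, because a plain alkyl or alkenyl arm is too close in size to the C1 methyl to direct the C5 substituent trans. The diketone enters the key step through its bis(silyl enol ether), so that no enolate ever faces a free carbonyl of this 1,5-diketone, which would otherwise close a six-membered aldol ring.

**Step 1**
Reactants: 1 3-methylcyclopent-2-en-1-one; 2 but-1-yn-1-yl(trimethyl)silane
Product: 5 triethyl({(3S)-3-methyl-3-[(1Z)-1-(trimethylsilyl)but-1-en-1-yl]cyclopent-1-en-1-yl}oxy)silane, via alkenylalane 3 (not isolated), via aluminium enolate 4 (not isolated)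
Conditions: iBu2AlH, hexane/THF, 55 °C; then enone 1, Cu(OTf)2 (5 mol %), chiral sulfonate-bearing imidazolinium salt (carbene ligand precursor, 6 mol %), THF, −30 °C; then Et3SiOTf, −30 → 0 °C
Reagents that add atoms: triethylsilyl trifluoromethanesulfonate, CC[Si](CC)(CC)OS(=O)(=O)C(F)(F)F
Why: syn-Hydroalumination puts aluminium on the silicon-bearing alkyne carbon, and copper-catalysed asymmetric conjugate addition of this silyl-substituted alkenylalane to the β-methyl enone (a known route to quaternary centres on cyclopentenones) sets C1 under control of the chiral carbene ligand, the regiodefined enolate being trapped on oxygen by the silyl triflate.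

**Step 2**
Reactants: 5 triethyl({(3S)-3-methyl-3-[(1Z)-1-(trimethylsilyl)but-1-en-1-yl]cyclopent-1-en-1-yl}oxy)silane; 6 acetaldehyde
Product: 7 (2S,3S)-2-(1-hydroxyethyl)-3-methyl-3-[(1Z)-1-(trimethylsilyl)but-1-en-1-yl]cyclopentan-1-one
Conditions: MeCHO (3 equiv), TiCl4 (1.1 equiv), CH2Cl2, −78 °C; aq. NaHCO3
Reagents that add atoms: none
Why: Mukaiyama aldol addition in which the aldehyde should approach C5 anti to the very bulky α-silylalkenyl group on the neighbouring quaternary C1, placing the C5 side chain trans to the future 2-oxobutyl arm, while the carbinol centre C6 is an inconsequential mixture.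

**Step 3**
Reactants: 7 (2S,3S)-2-(1-hydroxyethyl)-3-methyl-3-[(1Z)-1-(trimethylsilyl)but-1-en-1-yl]cyclopentan-1-one
Product: 8 (1R,2S,3S)-2-(1-hydroxyethyl)-3-methyl-1-(propan-2-yl)-3-[(1Z)-1-(trimethylsilyl)but-1-en-1-yl]cyclopentan-1-ol
Conditions: iPrMgCl (4 equiv), CeCl3 (4 equiv), THF, −78 → 0 °C; aq. NH4Cl
Reagents that add atoms: isopropylmagnesium chloride, CC(C)[Mg]Cl
Why: Organocerium 1,2-addition suppresses enolisation and β-hydride reduction of the hindered ketone (one equivalent is spent on the free hydroxyl), and the isopropyl group should enter C4 from the face opposite to the adjacent C5 side chain, so that the new hydroxyl is cis to that chain as in the target.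

**Step 4**
Reactants: 8 (1R,2S,3S)-2-(1-hydroxyethyl)-3-methyl-1-(propan-2-yl)-3-[(1Z)-1-(trimethylsilyl)but-1-en-1-yl]cyclopentan-1-ol
Product: 10 (1R,2S,3S)-2-(1-hydroxyethyl)-3-[2-hydroxy-1-(trimethylsilyl)butyl]-3-methyl-1-(propan-2-yl)cyclopentan-1-ol, via alkylborane 9 (not isolated)
Conditions: BH3·THF (5 equiv), THF, 0 °C → rt; then 3 M NaOH, 30% H2O2, 0 °C → rt
Reagents that add atoms: hydrogen peroxide, OO
Why: Hydroboration–oxidation of the vinylsilane (the standard route to β-hydroxysilanes) should place boron, and hence oxygen, on C9, the alkene carbon remote from silicon and from the quaternary centre, and hydrogen on C10; the new centres C9 and C10 do not matter because both are cleared in step 5.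

**Step 5**
Reactants: 10 (1R,2S,3S)-2-(1-hydroxyethyl)-3-[2-hydroxy-1-(trimethylsilyl)butyl]-3-methyl-1-(propan-2-yl)cyclopentan-1-ol
Product: 12 1-[(1R,2R,5R)-2-hydroxy-5-methyl-5-(2-oxobutyl)-2-(propan-2-yl)cyclopentyl]ethan-1-one, via silyl diketone 11 (not isolated)
Conditions: Dess–Martin periodinane (3 equiv), NaHCO3, CH2Cl2, 0 °C → rt; then Bu4NF, AcOH, THF, 0 °C
Reagents that add atoms: none
Why: Dess–Martin oxidation should convert both secondary alcohols into ketones and spare the tertiary C4 hydroxyl, and the resulting α-silyl ketone is protodesilylated by buffered fluoride through its C9=C10 enolate, which unveils the 2-oxobutyl arm; C5, now α to the acetyl group, should hold its configuration because the acetyl group is trans to both the isopropyl group and the C1 arm.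

**Step 6**
Reactants: 12 1-[(1R,2R,5R)-2-hydroxy-5-methyl-5-(2-oxobutyl)-2-(propan-2-yl)cyclopentyl]ethan-1-one
Product: 13 1-[(1R,2R,5R)-5-methyl-5-(2-oxobutyl)-2-(propan-2-yl)-2-[(triethylsilyl)oxy]cyclopentyl]ethan-1-one
Conditions: Et3SiOTf, 2,6-lutidine, CH2Cl2, −78 → 0 °C
Reagents that add atoms: triethylsilyl trifluoromethanesulfonate, CC[Si](CC)(CC)OS(=O)(=O)C(F)(F)F
Why: Silylation of the hindered tertiary alcohol with a silyl triflate and a weak hindered base masks the C4 oxygen, which as an alkoxide β to the C6 carbonyl would open the cyclopentane by retro-aldol cleavage under the basic conditions of step 7.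

**Step 7**
Reactants: 13 1-[(1R,2R,5R)-5-methyl-5-(2-oxobutyl)-2-(propan-2-yl)-2-[(triethylsilyl)oxy]cyclopentyl]ethan-1-one
Product: 16 (3R,3aR,6S,8aR)-6,8a-dimethyl-3-(propan-2-yl)-3-[(triethylsilyl)oxy]octahydroazulene-4,7-dione, via bis(silyl enol ether) 14 (not isolated), via dilithium bis-enolate 15 (not isolated)
Conditions: LiN(iPr)2 (3 equiv), Me3SiCl (6 equiv), THF, −78 °C (internal quench); evaporate, pentane, filter; MeLi (2.1 equiv), THF, 0 °C → rt; slow addition to Cu(OTf)2 (2.5 equiv), iPrCN/THF, −78 → 0 °C, 0.005 M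
Reagents that add atoms: none
Why: One-electron oxidation of one enolate by the copper salt gives an α-keto radical (or its copper-bound enolate) that adds to the carbon terminus of the second enolate, and a second one-electron oxidation of the resulting ketyl delivers the 1,4-diketone; the closest known reaction is the intramolecular oxidative coupling of ketone bis-enolates with cupric or ferric salts. The ring C1, C5, C6, C7, C8, C9, C10 closes in a 7-endo-trig mode, the C8 radical attacking the terminal carbon C7 of the C6 enolate, with the trans arms on the cyclopentane holding C7 and C8 within reach. The only new stereocentre, C8, should follow the preference of its methyl group for a pseudo-equatorial position in the chair-like closing transition state; it is α to the C9 carbonyl, hence epimerisable, and is erased in step 8. The step needs site selectivity (C7 and C8, not C5 or C10) and ring closure over dimerisation: C5–H is buried between fully substituted C1 and C4 and C10–H2 is neopentylic, so kinetic enolisation goes to the methyl and ethyl termini. The internal silyl quench prevents the six-membered aldol closure open to a mono-enolate of this 1,5-diketone, MeLi then releases both enolates with no free carbonyl present, and slow inverse addition at high dilution disfavours intermolecular coupling. The triflate counter-ion cannot be transferred to the radical, which avoids the α-chlorination possible with CuCl2.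

**Step 8**
Reactants: 16 (3R,3aR,6S,8aR)-6,8a-dimethyl-3-(propan-2-yl)-3-[(triethylsilyl)oxy]octahydroazulene-4,7-dione
Product: 17 (3R,3aR,8aR)-6,8a-dimethyl-4-oxo-3-(propan-2-yl)-3-[(triethylsilyl)oxy]-1,2,3,3a,4,5,8,8a-octahydroazulen-7-yl trifluoromethanesulfonate
Conditions: Tf2O (1.1 equiv), 2,6-di-tert-butyl-4-methylpyridine (1.3 equiv), CH2Cl2, 0 °C → rt
Reagents that add atoms: trifluoromethanesulfonic anhydride, O=S(=O)(OS(=O)(=O)C(F)(F)F)C(F)(F)F
Why: Enol triflate formation without an enolate: the anhydride should activate the more accessible C9 carbonyl (C6 is shielded by C5 with its two fully substituted neighbours and the silyl ether), and the hindered base removes the C8 proton to give the more substituted C8=C9 enol triflate, which also erases the C8 stereocentre.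

**Step 9**
Reactants: 17 (3R,3aR,8aR)-6,8a-dimethyl-4-oxo-3-(propan-2-yl)-3-[(triethylsilyl)oxy]-1,2,3,3a,4,5,8,8a-octahydroazulen-7-yl trifluoromethanesulfonate
Product: 18 (3R,3aR,8aR)-6,8a-dimethyl-3-(propan-2-yl)-3-[(triethylsilyl)oxy]-2,3,3a,5,8,8a-hexahydroazulen-4(1H)-one
Conditions: Pd(PPh3)4 (5 mol %), LiCl (3 equiv), Bu3SnH (1.2 equiv, slow addition), THF, 50 °C
Reagents that add atoms: none
Why: Palladium-catalysed reduction of the enol triflate (oxidative addition, hydride transfer from tin, reductive elimination) replaces triflate by hydrogen without moving the C8=C9 double bond, and the neutral medium should keep the β,γ-unsaturated C6 ketone out of conjugation.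

**Step 10**
Reactants: 18 (3R,3aR,8aR)-6,8a-dimethyl-3-(propan-2-yl)-3-[(triethylsilyl)oxy]-2,3,3a,5,8,8a-hexahydroazulen-4(1H)-one
Product: 19 (3R,3aR,8aR)-3-hydroxy-6,8a-dimethyl-3-(propan-2-yl)-2,3,3a,5,8,8a-hexahydroazulen-4(1H)-one
Conditions: HF·pyridine, pyridine, THF, 0 °C → rt
Reagents that add atoms: none
Why: Fluoride-driven cleavage of the tertiary silyl ether under buffered, weakly acidic conditions should free the C4 hydroxyl without retro-aldol opening or alkene migration.

**Step 11**
Reactants: 19 (3R,3aR,8aR)-3-hydroxy-6,8a-dimethyl-3-(propan-2-yl)-2,3,3a,5,8,8a-hexahydroazulen-4(1H)-one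
Product: 20 (3R,3aS,4S,8aR)-6,8a-dimethyl-3-(propan-2-yl)-1,2,3,3a,4,5,8,8a-octahydroazulene-3,4-diol
Conditions: Me4NBH(OAc)3 (5 equiv), AcOH/MeCN 1:1, −30 → −20 °C; aq. potassium sodium tartrate
Reagents that add atoms: none
Why: Hydroxyl-directed (Evans–Saksena) reduction: the borohydride binds the 4β-oxygen, which the trans ring fusion tilts over the β face of the C6 carbonyl, and delivers hydride internally from that face (the one closed to external hydrides by the angular methyl), which should give the 6α-alcohol.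

**Step 12**
Reactants: 20 (3R,3aS,4S,8aR)-6,8a-dimethyl-3-(propan-2-yl)-1,2,3,3a,4,5,8,8a-octahydroazulene-3,4-diol; 21 4-methoxybenzoyl chloride
Product: 22 (3R,3aS,4S,8aR)-3-hydroxy-6,8a-dimethyl-3-(propan-2-yl)-1,2,3,3a,4,5,8,8a-octahydroazulen-4-yl 4-methoxybenzoate
Conditions: pyridine, DMAP (0.2 equiv), CH2Cl2, rt → 40 °C
Reagents that add atoms: none
Why: Nucleophile-catalysed acylation should occur only at the secondary C6 hydroxyl, the tertiary C4 hydroxyl being too hindered to react.

**Step 13**
Reactants: 22 (3R,3aS,4S,8aR)-3-hydroxy-6,8a-dimethyl-3-(propan-2-yl)-1,2,3,3a,4,5,8,8a-octahydroazulen-4-yl 4-methoxybenzoate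
Product: 23 (1R,4R,5S,6S,8R,9S)-8,9-epoxy-4-hydroxydaucan-6-yl 4-methoxybenzoate
Conditions: mCPBA, NaHCO3, CH2Cl2, 0 °C
Reagents that add atoms: 3-chloroperoxybenzoic acid, OOC(=O)c1cccc(Cl)c1
Why: Prilezhaev epoxidation of the only alkene; the peracid should approach C8=C9 from the α face, anti to the pseudo-axial C1 methyl that sits 1,3 to C9 on the β face, giving the 8α,9α-epoxide (8R,9S).

**Compound list**

1 | 3-methylcyclopent-2-en-1-one | CC1=CC(=O)CC1 | starting material
2 | but-1-yn-1-yl(trimethyl)silane | CCC#C[Si](C)(C)C | starting material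
3 | (Z)-bis(2-methylpropyl)[1-(trimethylsilyl)but-1-en-1-yl]aluminium | CC/C=C(\[Si](C)(C)C)[Al](CC(C)C)CC(C)C | intermediate
4 | bis(2-methylpropyl)aluminium enolate (O on C4, C4=C5) of (3S)-3-methyl-3-[(1Z)-1-(trimethylsilyl)but-1-en-1-yl]cyclopentan-1-one | CC/C=C(\[Si](C)(C)C)[C@@]1(C)CCC(O[Al](CC(C)C)CC(C)C)=C1 | intermediate
5 | triethyl({(3S)-3-methyl-3-[(1Z)-1-(trimethylsilyl)but-1-en-1-yl]cyclopent-1-en-1-yl}oxy)silane | CC/C=C(\[Si](C)(C)C)[C@@]1(C)CCC(O[Si](CC)(CC)CC)=C1 | intermediate
6 | acetaldehyde | CC=O | starting material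
7 | (2S,3S)-2-(1-hydroxyethyl)-3-methyl-3-[(1Z)-1-(trimethylsilyl)but-1-en-1-yl]cyclopentan-1-one (carbinol epimers) | CC/C=C(\[Si](C)(C)C)[C@@]1(C)CCC(=O)[C@@H]1C(C)O | intermediate
8 | (1R,2S,3S)-2-(1-hydroxyethyl)-3-methyl-1-(propan-2-yl)-3-[(1Z)-1-(trimethylsilyl)but-1-en-1-yl]cyclopentan-1-ol | CC/C=C(\[Si](C)(C)C)[C@@]1(C)CC[C@@](O)(C(C)C)[C@@H]1C(C)O | intermediate
9 | alkylborane from 8 (BH2 on C9, H on C10; hydroxyl groups drawn free) | CCC(B)C([Si](C)(C)C)[C@@]1(C)CC[C@@](O)(C(C)C)[C@@H]1C(C)O | intermediate
10 | (1R,2S,3S)-2-(1-hydroxyethyl)-3-[2-hydroxy-1-(trimethylsilyl)butyl]-3-methyl-1-(propan-2-yl)cyclopentan-1-ol | CCC(O)C([Si](C)(C)C)[C@@]1(C)CC[C@@](O)(C(C)C)[C@@H]1C(C)O | intermediate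
11 | 1-{(1R,2R,5S)-2-hydroxy-5-methyl-5-[2-oxo-1-(trimethylsilyl)butyl]-2-(propan-2-yl)cyclopentyl}ethan-1-one | CCC(=O)C([Si](C)(C)C)[C@@]1(C)CC[C@@](O)(C(C)C)[C@@H]1C(C)=O | intermediate
12 | 1-[(1R,2R,5R)-2-hydroxy-5-methyl-5-(2-oxobutyl)-2-(propan-2-yl)cyclopentyl]ethan-1-one | CCC(=O)C[C@@]1(C)CC[C@@](O)(C(C)C)[C@@H]1C(C)=O | intermediate
13 | 1-[(1R,2R,5R)-5-methyl-5-(2-oxobutyl)-2-(propan-2-yl)-2-[(triethylsilyl)oxy]cyclopentyl]ethan-1-one | CCC(=O)C[C@@]1(C)CC[C@@](O[Si](CC)(CC)CC)(C(C)C)[C@@H]1C(C)=O | intermediate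
14 | bis(trimethylsilyl enol ether) of 13 (C6=C7 and C8=C9) | CC=C(O[Si](C)(C)C)C[C@@]1(C)CC[C@@](O[Si](CC)(CC)CC)(C(C)C)[C@@H]1C(=C)O[Si](C)(C)C | intermediate
15 | dilithium bis-enolate of 13 (C6=C7 and C8=C9) | CC=C(O[Li])C[C@@]1(C)CC[C@@](O[Si](CC)(CC)CC)(C(C)C)[C@@H]1C(=C)O[Li] | intermediate
16 | (3R,3aR,6S,8aR)-6,8a-dimethyl-3-(propan-2-yl)-3-[(triethylsilyl)oxy]octahydroazulene-4,7-dione | O=C1C[C@H](C)C(=O)C[C@@]2(C)CC[C@@](O[Si](CC)(CC)CC)(C(C)C)[C@H]12 | intermediate
17 | (3R,3aR,8aR)-6,8a-dimethyl-4-oxo-3-(propan-2-yl)-3-[(triethylsilyl)oxy]-1,2,3,3a,4,5,8,8a-octahydroazulen-7-yl trifluoromethanesulfonate | O=C1CC(C)=C(OS(=O)(=O)C(F)(F)F)C[C@@]2(C)CC[C@@](O[Si](CC)(CC)CC)(C(C)C)[C@H]12 | intermediate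
18 | (3R,3aR,8aR)-6,8a-dimethyl-3-(propan-2-yl)-3-[(triethylsilyl)oxy]-2,3,3a,5,8,8a-hexahydroazulen-4(1H)-one | O=C1CC(C)=CC[C@@]2(C)CC[C@@](O[Si](CC)(CC)CC)(C(C)C)[C@H]12 | intermediate
19 | (3R,3aR,8aR)-3-hydroxy-6,8a-dimethyl-3-(propan-2-yl)-2,3,3a,5,8,8a-hexahydroazulen-4(1H)-one | O=C1CC(C)=CC[C@@]2(C)CC[C@@](O)(C(C)C)[C@H]12 | intermediate
20 | (3R,3aS,4S,8aR)-6,8a-dimethyl-3-(propan-2-yl)-1,2,3,3a,4,5,8,8a-octahydroazulene-3,4-diol (jaeschkeanadiol) | O[C@H]1CC(C)=CC[C@@]2(C)CC[C@@](O)(C(C)C)[C@H]12 | intermediate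
21 | 4-methoxybenzoyl chloride | COc1ccc(C(Cl)=O)cc1 | starting material
22 | (3R,3aS,4S,8aR)-3-hydroxy-6,8a-dimethyl-3-(propan-2-yl)-1,2,3,3a,4,5,8,8a-octahydroazulen-4-yl 4-methoxybenzoate | COc1ccc(C(=O)O[C@H]2CC(C)=CC[C@@]3(C)CC[C@@](O)(C(C)C)[C@H]23)cc1 | intermediate
23 | (1R,4R,5S,6S,8R,9S)-8,9-epoxy-4-hydroxydaucan-6-yl 4-methoxybenzoate (CNP0235939.1) | COc1ccc(C(=O)O[C@H]2C[C@@]3(C)O[C@H]3C[C@@]3(C)CC[C@@](O)(C(C)C)[C@H]23)cc1 | target

**Totals.** 13 steps in all; the longest linear sequence is 13 steps (1 and 2 to 23).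

**The three steps most likely to fail**

Step 7 (key step). Intermolecular coupling, or simple oxidation of one enolate, may outrun closure of the seven-membered ring. The same C7–C8 bond would then be made by a polar closure that sets out from 13. The bis(trimethylsilyl enol ether) 14 is prepared as in step 7 and treated with N-bromosuccinimide (1 equiv, THF, −78 °C), which should brominate the more substituted, more electron-rich C8=C9 enol ether and give the C8 bromo ketone with the C6 enol ether intact F1. Tetrabutylammonium difluorotriphenylsilicate in THF then frees the C7 enolate, which displaces the activated secondary bromide in a 7-exo-tet alkylation and comes back to the route at 16.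

Step 8. Site selectivity may be poor: the activated C9 carbonyl may lose the C10 proton instead of the C8 proton, or the C6 carbonyl may be triflated. The fallback sets out from 16 and fixes the alkene position by structure. IBX (DMSO/toluene, 70 °C) can dehydrogenate only C7–C8, because the other α-carbons, C5 and C10, have no β-hydrogen, and gives the C7=C8 ene-dione F2. 4-Methylbenzenesulfonohydrazide condenses at the less hindered C9 carbonyl to give the C9 tosylhydrazone F3. Catecholborane followed by NaOAc·3H2O reduces the hydrazone, and the allylic diazene so formed loses nitrogen with 1,3-transposition, which places the double bond at C8=C9 and a hydrogen on C7. This comes back to the route at 18 and bypasses 17.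

Step 3. The hindered ketone may be enolised or reduced by β-hydride transfer instead of adding the isopropyl group, and the alkoxide of the aldol may lose acetaldehyde by retro-aldol cleavage. The fallback sets out from 7 and uses a smaller nucleophile without β-hydrogen: prop-1-en-2-ylmagnesium bromide with CeCl3 (THF, −78 °C) should give the isopropenyl carbinol F4. Hydrogenation with RhCl(PPh3)3 under H2 then saturates only the 1,1-disubstituted alkene, the hindered trisubstituted vinylsilane staying intact, and comes back to the route at 8.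

**Further compounds**

F1 | step 7 | C8 bromo ketone from 14 with the C6 trimethylsilyl enol ether kept: ({1-[(1S,2R,5R)-5-(3-bromo-2-oxobutyl)-5-methyl-2-(propan-2-yl)-2-[(triethylsilyl)oxy]cyclopentyl]ethenyl}oxy)trimethylsilane | CC(Br)C(=O)C[C@@]1(C)CC[C@@](O[Si](CC)(CC)CC)(C(C)C)[C@@H]1C(=C)O[Si](C)(C)C
F2 | step 8 | (3R,3aR,8aR)-6,8a-dimethyl-3-(propan-2-yl)-3-[(triethylsilyl)oxy]-1,2,3,3a,8,8a-hexahydroazulene-4,7-dione | O=C1C=C(C)C(=O)C[C@@]2(C)CC[C@@](O[Si](CC)(CC)CC)(C(C)C)[C@H]12
F3 | step 8 | C9 4-methylbenzenesulfonylhydrazone of F2 | O=C1C=C(C)C(=NNS(=O)(=O)c3ccc(C)cc3)C[C@@]2(C)CC[C@@](O[Si](CC)(CC)CC)(C(C)C)[C@H]12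
F4 | step 3 | (1S,2S,3S)-2-(1-hydroxyethyl)-3-methyl-1-(prop-1-en-2-yl)-3-[(1Z)-1-(trimethylsilyl)but-1-en-1-yl]cyclopentan-1-ol | CC/C=C(\[Si](C)(C)C)[C@@]1(C)CC[C@@](O)(C(C)=C)[C@@H]1C(C)O
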